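**Strategy.** Ring A (C6–C11, target numbering) is cut at C8–C9 and C10–C11, so that its C9–C10 ethano bridge is ethylene. The feature exploited is the 1,4-relationship, across ring A, of the bromine-bearing C8 and the methylidene-bearing C11, which flank the adjacent quaternary carbons C7 and C6. In one rhodium-catalysed operation an aldehyde (future C8) and a terminal alkyne (future C11=CH2) on those two carbons take up ethylene, closing ring A as a 4-methylidenecyclohexanone. The precursor is a ring B cyclohexene whose quaternary carbon carries an ethynyl group and a CMe2–CHO arm; it comes from an enantioselective Diels–Alder spirolactone. Reduction, invertive bromination and bromohydrin formation follow.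

Key step: step 6

Numbering used for the target and for 11: spiro[5.5]undecane with ring B = C1–C5 (C2 = CHBr, C3 = C(CH3)OH), C6 = spiro carbon, ring A = C7 (CMe2), C8 (CHBr), C9, C10, C11 (C=CH2).

Lactone 2 has no α-hydrogen and a locked s-cis enoate, so the facial sense of the oxazaborolidinium catalyst in step 2 is not assigned in advance; the antipode that furnishes 4 is to be used.

Step 1
Reactants: 1 4,4-dimethyldihydrofuran-2,3-dione (ketopantolactone)
Product: 2 4,4-dimethyl-3-methylidenedihydrofuran-2(3H)-one
Conditions: Ph3PCH3Br, KN(SiMe3)2, THF, 0 °C; ylide added to 1 at −78 °C, then to 0 °C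
Reagents that add atoms: methyltriphenylphosphonium bromide, C[P+](c1ccccc1)(c1ccccc1)c1ccccc1.[Br-]
Why: Wittig olefination: the salt-free ylide attacks the non-enolisable ketone carbonyl of the α-keto lactone, which is far more electrophilic than the lactone carbonyl, and adding the ylide to the ketone at low temperature should keep it from adding to the Michael-acceptor product; no stereocenter is formed.

Step 2
Reactants: 2 4,4-dimethyl-3-methylidenedihydrofuran-2(3H)-one; 3 isoprene
Product: 4 (5S)-4,4,8-trimethyl-2-oxaspiro[4.5]dec-7-en-1-one
Conditions: 3,3-diphenyl-1-(2-methylphenyl)tetrahydro-1H,3H-pyrrolo[1,2-c][1,3,2]oxazaborole (20 mol%, its enantiomer chosen for the (5S)-spirolactone), AlBr3 (16 mol%), isoprene (5 equiv), CH2Cl2, −40 to −20 °C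
Reagents that add atoms: none
Why: Lewis-acid-catalysed Diels–Alder reaction: boron coordination lowers the LUMO of the s-cis-locked enoate, isoprene adds in the para orientation (its C1 bonds to the exocyclic CH2, its C4 to the α-carbon), and the chiral oxazaborolidinium blocks one face of the dienophile so that the quaternary carbon, the future spiro centre C6, should form with the (5S) configuration.

Step 3
Reactants: 4 (5S)-4,4,8-trimethyl-2-oxaspiro[4.5]dec-7-en-1-one
Product: 5 (5S)-4,4,8-trimethyl-2-oxaspiro[4.5]dec-7-en-1-ol (lactol, both anomers)
Conditions: iBu2AlH (1.1 equiv), CH2Cl2, −78 °C; aqueous potassium sodium tartrate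
Reagents that add atoms: none
Why: Partial reduction of a lactone: the tetrahedral aluminium hemiacetal is stable at −78 °C and gives the lactol on hydrolysis, the quaternary stereocenter not being involved.

Step 4
Reactants: 5 (5S)-4,4,8-trimethyl-2-oxaspiro[4.5]dec-7-en-1-ol
Product: 6 2-[(1R)-1-ethynyl-4-methylcyclohex-3-en-1-yl]-2-methylpropan-1-ol
Conditions: dimethyl (1-diazo-2-oxopropyl)phosphonate (2 equiv), K2CO3 (3 equiv), MeOH, 0 to 40 °C
Reagents that add atoms: dimethyl (1-diazo-2-oxopropyl)phosphonate, CC(=O)C(=[N+]=[N-])P(=O)(OC)OC
Why: Seyferth–Gilbert homologation under Ohira–Bestmann conditions: the diazophosphonate anion adds to the non-enolisable hydroxy aldehyde in equilibrium with the lactol and the resulting alkylidene carbene rearranges by 1,2-hydrogen shift to the terminal alkyne, with the adjacent stereocenter untouched.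

Step 5
Reactants: 6 2-[(1R)-1-ethynyl-4-methylcyclohex-3-en-1-yl]-2-methylpropan-1-ol
Product: 7 2-[(1R)-1-ethynyl-4-methylcyclohex-3-en-1-yl]-2-methylpropanal
Conditions: Dess–Martin periodinane, CH2Cl2, 0 °C to rt
Reagents that add atoms: none
Why: Dess–Martin oxidation converts the neopentylic primary alcohol into the α-quaternary aldehyde, which cannot enolise or epimerise, and leaves alkyne and alkene intact.

Step 6
Reactants: 7 2-[(1R)-1-ethynyl-4-methylcyclohex-3-en-1-yl]-2-methylpropanal; 8 ethylene
Product: 9 (6R)-1,1,9-trimethyl-5-methylidenespiro[5.5]undec-8-en-2-one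
Conditions: [Rh(dppe)]2(BF4)2 (5 mol%; dppe = 1,2-bis(diphenylphosphino)ethane), ethylene (10 bar), CH2Cl2, 25 to 40 °C, slow addition of 7
Reagents that add atoms: none
Why: Proposed new method: oxidative addition of the aldehyde C–H bond of 7 to cationic monovalent rhodium gives an acyl rhodium hydride, syn hydrorhodation of the tethered terminal alkyne (hydride to the terminal carbon) gives a five-membered acyl–alkenyl rhodacycle, ethylene inserts into one Rh–C bond, and C–C reductive elimination from the seven-membered rhodacycle releases the cyclohexanone. The closest known reaction type is the rhodium-catalysed [4+2] annulation of 4-alkynals with alkynes and with acrylamides, which intercepts the same rhodacycle; ethylene and a terminal alkynal have not been shown in it. Ring A is closed by formal [4+2] annulation, that is 5-exo-dig hydrometalation followed by a two-carbon ring expansion, and both new bonds (C8–C9 and C10–C11 of the target) come from the one ethylene molecule. No stereocenter is created: C11 becomes the methylidene carbon, C8 the carbonyl carbon, and the spiro centre is not touched. The step needs chemoselectivity for ethylene insertion over intramolecular trans hydroacylation to a cyclopentenone, over decarbonylation and over β-hydride elimination; ethylene pressure, the quaternary α-carbon of the aldehyde, the geminal substitution of the tether and the cyclic nature of the alkyl rhodium intermediate should secure it. Ethylene being symmetrical, no regiochemical question arises, and the terminal alkyne gives =CH2, so no alkene geometry is at stake.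

Step 7
Reactants: 9 (6R)-1,1,9-trimethyl-5-methylidenespiro[5.5]undec-8-en-2-one
Product: 10 (2R,6R)-1,1,9-trimethyl-5-methylidenespiro[5.5]undec-8-en-2-ol
Conditions: (S)-1-methyl-3,3-diphenyltetrahydro-1H,3H-pyrrolo[1,2-c][1,3,2]oxazaborole (20 mol%), catecholborane (2 equiv), toluene, −78 to −30 °C; aqueous work-up
Reagents that add atoms: none
Why: Corey–Bakshi–Shibata reduction: the (S)-oxazaborolidine binds the ketone with the quaternary C1 as the large and the C3 methylene as the small substituent and delivers hydride to give the (2R) carbinol under reagent control, the remote spiro centre exerting no bias, while catecholborane at low temperature does not hydroborate the two alkenes.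

Step 8
Reactants: 10 (2R,6R)-1,1,9-trimethyl-5-methylidenespiro[5.5]undec-8-en-2-ol
Product: 11 (6R,8S)-8-bromo-3,7,7-trimethyl-11-methylidenespiro[5.5]undec-2-ene
Conditions: CBr4 (2.5 equiv), PPh3 (2.6 equiv), CH2Cl2, 0 °C to rt
Reagents that add atoms: tetrabromomethane, BrC(Br)(Br)Br
Why: Appel reaction: the alkoxyphosphonium ion, axial in the reacting chair of ring A, is displaced by bromide in an SN2 process with inversion, which turns the (2R) alcohol into the equatorial (8S) bromide, a substitution that is known for axial neopentylic cyclohexanols under these non-ionising conditions.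

Step 9
Reactants: 11 (6R,8S)-8-bromo-3,7,7-trimethyl-11-methylidenespiro[5.5]undec-2-ene
Product: 12 (2R,3R,6R,8S)-2,8-dibromo-3,7,7-trimethyl-11-methylidenespiro[5.5]undecan-3-ol
Conditions: NBS (1.05 equiv), acetone/H2O 4:1, 0 °C, dark
Reagents that add atoms: N-bromosuccinimide, O=C1CCC(=O)N1Br; water, O
Why: Bromohydrin formation: the trisubstituted ring B alkene, more nucleophilic than the neopentylic methylidene of ring A, takes up Br+ on the face remote from the pseudoaxial C11 arm of the spiro carbon and water opens the bromonium ion at the tertiary C3 with inversion (Markovnikov), which sets C2 (R) and C3 (R) as the trans bromohydrin with bromine and hydroxyl equatorial.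

**Compound list**

1 | 4,4-dimethyldihydrofuran-2,3-dione (ketopantolactone) | CC1(C)COC(=O)C1=O | starting material
2 | 4,4-dimethyl-3-methylidenedihydrofuran-2(3H)-one | C=C1C(=O)OCC1(C)C | intermediate
3 | isoprene (2-methylbuta-1,3-diene) | C=CC(C)=C | starting material
4 | (5S)-4,4,8-trimethyl-2-oxaspiro[4.5]dec-7-en-1-one | O=C1OCC(C)(C)[C@@]12CCC(C)=CC2 | intermediate
5 | (5S)-4,4,8-trimethyl-2-oxaspiro[4.5]dec-7-en-1-ol (lactol, both anomers) | OC1OCC(C)(C)[C@@]12CCC(C)=CC2 | intermediate
6 | 2-[(1R)-1-ethynyl-4-methylcyclohex-3-en-1-yl]-2-methylpropan-1-ol | OCC(C)(C)[C@]1(C#C)CCC(C)=CC1 | intermediate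
7 | 2-[(1R)-1-ethynyl-4-methylcyclohex-3-en-1-yl]-2-methylpropanal | O=CC(C)(C)[C@]1(C#C)CCC(C)=CC1 | intermediate
8 | ethylene | C=C | starting material
9 | (6R)-1,1,9-trimethyl-5-methylidenespiro[5.5]undec-8-en-2-one | C=C1CCC(=O)C(C)(C)[C@@]12CCC(C)=CC2 | intermediate
10 | (2R,6R)-1,1,9-trimethyl-5-methylidenespiro[5.5]undec-8-en-2-ol | C=C1CC[C@@H](O)C(C)(C)[C@@]12CCC(C)=CC2 | intermediate
11 | (6R,8S)-8-bromo-3,7,7-trimethyl-11-methylidenespiro[5.5]undec-2-ene | C=C1CC[C@H](Br)C(C)(C)[C@@]12CCC(C)=CC2 | intermediate
12 | (2R,3R,6R,8S)-2,8-dibromo-3,7,7-trimethyl-11-methylidenespiro[5.5]undecan-3-ol | C=C1CC[C@H](Br)C(C)(C)[C@@]12CC[C@@](C)(O)[C@H](Br)C2 | target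

Total step count: 9. Longest linear sequence: 9 steps (1 to 12).

**Steps most likely to fail**

1. Step 6 (bears the label "Proposed new method:"). The acyl–alkenyl rhodacycle may collapse by intramolecular trans hydroacylation to a cyclopentenone, lose CO, or the alkyne may oligomerise, before ethylene is taken up. The fallback uses known chemistry, sets out from 7 and comes back at 9. CH2=CHMgBr (THF, −78 °C) adds to the aldehyde to give the allylic alcohol 4-[(1R)-1-ethynyl-4-methylcyclohex-3-en-1-yl]-4-methylpent-1-en-3-ol F1 (both carbinol epimers; this makes the C8–C9 bond). Dess–Martin oxidation gives the enone 4-[(1R)-1-ethynyl-4-methylcyclohex-3-en-1-yl]-4-methylpent-1-en-3-one F2. Bu3SnH/AIBN (benzene, 80 °C, high dilution) then closes ring A: the stannyl radical adds to the alkyne terminus and the alkenyl radical attacks the enone β-carbon in a 6-endo-trig closure (C10–C11 bond). This gives the vinylstannane (6S)-1,1,9-trimethyl-5-[(tributylstannyl)methylidene]spiro[5.5]undec-8-en-2-one F3, which has the same spatial arrangement as 9; the descriptor changes only because of the tin substituent. Protodestannylation (HCl, CH2Cl2, 0 °C) delivers 9. The two ring A bonds are then made in separate operations.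

2. Step 8. E2 elimination across C8–C9 (an anti-periplanar axial hydrogen is available) and ionisation with a 1,2-methyl shift from C7 may outrun the slow bimolecular substitution at the neopentylic carbon. The fallback sets out from 10 and comes back at 11. The alcohol is converted (ClCH2SO2Cl, pyridine, CH2Cl2, 0 °C) into (2R,6R)-1,1,9-trimethyl-5-methylidenespiro[5.5]undec-8-en-2-yl chloromethanesulfonate F4, an isolable ester with a small, highly nucleofugal leaving group. It is then displaced with LiBr (DMF, 50 °C) with inversion. Activation and displacement are thus separated and run without phosphonium species or acid.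

3. Step 2. Enantiofacial discrimination may be poor, or the cycloaddition slow, at the hindered α-methylene lactone, which lacks the α C–H contact that normally organises enoate dienophiles on this catalyst. The fallback sets out from 2 and comes back at 4; it makes the quaternary carbon without stereochemical demand and writes the absolute configuration afterwards by enantioselective deprotonation. Thermal Diels–Alder reaction of 2 with 2-(trimethylsilyloxy)buta-1,3-diene (toluene, 130 °C, sealed tube) gives the silyl enol ether 4,4-dimethyl-8-(trimethylsilyloxy)-2-oxaspiro[4.5]dec-7-en-1-one F5 (racemic, not isolated). Acidic work-up hydrolyses it to the achiral keto lactone 4,4-dimethyl-2-oxaspiro[4.5]decane-1,8-dione F6. Its ring B chair is locked by the equatorial CMe2 arm, so a chiral lithium amide (lithium bis[(S)-1-phenylethyl]amide with LiCl, THF, −78 °C; antipode chosen to give the (5S) series) should remove one of the two enantiotopic axial α-hydrogens. Trapping with N-(5-chloropyridin-2-yl)triflimide gives the enol triflate (5S)-4,4-dimethyl-1-oxo-2-oxaspiro[4.5]dec-7-en-8-yl trifluoromethanesulfonate F7. Methylation (MeMgBr, Fe(acac)3, THF/NMP, −30 °C) gives 4.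

**Further compounds**

F1 | step 6 | 4-[(1R)-1-ethynyl-4-methylcyclohex-3-en-1-yl]-4-methylpent-1-en-3-ol | C=CC(O)C(C)(C)[C@]1(C#C)CCC(C)=CC1
F2 | step 6 | 4-[(1R)-1-ethynyl-4-methylcyclohex-3-en-1-yl]-4-methylpent-1-en-3-one | C=CC(=O)C(C)(C)[C@]1(C#C)CCC(C)=CC1
F3 | step 6 | (6S)-1,1,9-trimethyl-5-[(tributylstannyl)methylidene]spiro[5.5]undec-8-en-2-one | CCCC[Sn](CCCC)(CCCC)C=C1CCC(=O)C(C)(C)[C@@]12CCC(C)=CC2
F4 | step 8 | (2R,6R)-1,1,9-trimethyl-5-methylidenespiro[5.5]undec-8-en-2-yl chloromethanesulfonate | C=C1CC[C@@H](OS(=O)(=O)CCl)C(C)(C)[C@@]12CCC(C)=CC2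
F5 | step 2 | 4,4-dimethyl-8-(trimethylsilyloxy)-2-oxaspiro[4.5]dec-7-en-1-one | O=C1OCC(C)(C)C12CCC(O[Si](C)(C)C)=CC2
F6 | step 2 | 4,4-dimethyl-2-oxaspiro[4.5]decane-1,8-dione | O=C1OCC(C)(C)C12CCC(=O)CC2
F7 | step 2 | (5S)-4,4-dimethyl-1-oxo-2-oxaspiro[4.5]dec-7-en-8-yl trifluoromethanesulfonate | O=C1OCC(C)(C)[C@@]12CCC(OS(=O)(=O)C(F)(F)F)=CC2
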